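**Retrosynthetic overview**
- The target comes from its hexabenzyl ether by one neutral global hydrogenolysis at the end.
- Key disconnection: the bond between flavanone C3 and flavone C3. The flavone C3, normally nucleophilic, is reversed in polarity as a flavon-3-yl(aryl)iodonium salt (a vinylogous enolonium equivalent) and joined to the enol silane of the (2S)-flavanone under copper catalysis; C3 is set trans to the C2 aryl group in the bond-forming event.
- Flavanone half: 5,7-bis(benzyloxy)chromone plus an arylboronic acid, with C2 set by Rh-catalysed asymmetric 1,4-addition; the chromone comes from phloroacetophenone.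
- Flavone half: apigenin, benzylated, lithiated and iodinated at C3, then oxidised to the iodonium salt.
- Ring order: the flavone rings are bought intact, ring C of the flavanone half is closed at the chromone stage, and no ring is formed after the union.

Assumption: the (S)-configured biaryl diphosphine gives the (2S)-flavanone (the facial sense known for (S)-BINAP-type ligands with cyclic enones); if the opposite sense is found, the (R)-ligand is used.

**Step 1**
Reactants: 1 2',4',6'-trihydroxyacetophenone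
Product: 2 1-[2,4-bis(benzyloxy)-6-hydroxyphenyl]ethan-1-one
Conditions: BnBr (2.05 equiv), K2CO3 (2.2 equiv), DMF, rt
Reagents that add atoms: benzyl bromide, BrCc1ccccc1
Why: Williamson ether synthesis in which the 4-OH and one of the two equivalent ortho OH groups are alkylated, while the remaining ortho OH is hydrogen-bonded to the ketone and stays free.

**Step 2**
Reactants: 2 1-[2,4-bis(benzyloxy)-6-hydroxyphenyl]ethan-1-one
Product: 4 5,7-bis(benzyloxy)-4H-chromen-4-one, via enaminone 3 (not isolated)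
Conditions: Me2NCH(OMe)2 (3 equiv), toluene, 95 °C; then 2 M HCl (aq), CH2Cl2, 40 °C
Reagents that add atoms: N,N-dimethylformamide dimethyl acetal, COC(OC)N(C)C
Why: Condensation of the methyl ketone with the formamide acetal gives the enaminone, and acid-promoted cyclisation with loss of dimethylamine is the standard chromone annulation of 2-hydroxyacetophenones.

**Step 3**
Reactants: 4 5,7-bis(benzyloxy)-4H-chromen-4-one; 5 [4-(benzyloxy)phenyl]boronic acid
Product: 6 (2S)-5,7-bis(benzyloxy)-2-[4-(benzyloxy)phenyl]-2,3-dihydro-4H-chromen-4-one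
Conditions: 5 (2 equiv), [Rh(OH)(cod)]2 (2 mol%), (S)-MeO-F12-BIPHEP [(S)-6,6'-dimethoxy-2,2'-bis{bis(3,4,5-trifluorophenyl)phosphino}-1,1'-biphenyl] (4.4 mol%), toluene/H2O 20:1, 40 °C; recrystallise to >99% ee
Reagents that add atoms: none
Why: Rhodium-catalysed asymmetric 1,4-addition (Hayashi–Miyaura reaction) in which the diphosphine-bound aryl–rhodium species adds across C2=C3 on one face to set C2 as S, the electron-poor ligand allowing a temperature low enough that the flavanone neither ring-opens nor racemises.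

**Step 4**
Reactants: 7 apigenin (5,7-dihydroxy-2-(4-hydroxyphenyl)-4H-chromen-4-one)
Product: 8 5,7-bis(benzyloxy)-2-[4-(benzyloxy)phenyl]-4H-chromen-4-one
Conditions: BnBr (3.6 equiv), K2CO3 (4 equiv), DMF, 80 °C
Reagents that add atoms: benzyl bromide, BrCc1ccccc1
Why: Exhaustive Williamson etherification, the chelated 5-OH reacting last and needing excess reagent and heat.

**Step 5**
Reactants: 8 5,7-bis(benzyloxy)-2-[4-(benzyloxy)phenyl]-4H-chromen-4-one
Product: 10 5,7-bis(benzyloxy)-2-[4-(benzyloxy)phenyl]-3-iodo-4H-chromen-4-one, via 3-lithioflavone 9 (not isolated)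
Conditions: LiN(iPr)2 (1.2 equiv), THF, −78 °C, 30 min; then I2 (1.3 equiv), −78 °C; aq Na2S2O3
Reagents that add atoms: iodine, [I][I]
Why: Deprotonation of the vinylic C3–H next to the carbonyl (C3 lithiation of a flavone) and iodine quench place iodine at C3 with a regiochemistry that electrophilic iodination of the electron-rich ring A could not guarantee, the lithio species being kept at −78 °C because it ring-opens to an ynone phenoxide on warming.

**Step 6**
Reactants: 10 5,7-bis(benzyloxy)-2-[4-(benzyloxy)phenyl]-3-iodo-4H-chromen-4-one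
Product: 13 [5,7-bis(benzyloxy)-2-[4-(benzyloxy)phenyl]-4-oxo-4H-chromen-3-yl](2,4,6-trimethoxyphenyl)iodonium trifluoromethanesulfonate, via hydroxy(tosyloxy)iodane 11 (not isolated), via iodonium tosylate 12 (not isolated)
Conditions: mCPBA (1.1 equiv), TsOH·H2O (1.1 equiv), CH2Cl2/CF3CH2OH 1:1, rt; then 1,3,5-trimethoxybenzene (1.1 equiv), rt; then aq NaOTf, precipitate from Et2O
Reagents that add atoms: 1,3,5-trimethoxybenzene, COc1cc(OC)cc(OC)c1; sodium trifluoromethanesulfonate, [Na+].[O-]S(=O)(=O)C(F)(F)F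
Why: One-pot oxidation of the iodide to a Koser-type hydroxy(tosyloxy)iodane and electrophilic aromatic substitution on trimethoxybenzene give an unsymmetrical iodonium salt in which trimethoxyphenyl is a non-transferring dummy group and the flavone C3 has become an electrophilic, enolonium-type carbon, anion metathesis then installing the weakly coordinating triflate.

**Step 7**
Reactants: 6 (2S)-5,7-bis(benzyloxy)-2-[4-(benzyloxy)phenyl]-2,3-dihydro-4H-chromen-4-one; 13 [5,7-bis(benzyloxy)-2-[4-(benzyloxy)phenyl]-4-oxo-4H-chromen-3-yl](2,4,6-trimethoxyphenyl)iodonium trifluoromethanesulfonate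
Product: 15 (2S,3R)-5,7-bis(benzyloxy)-2-[4-(benzyloxy)phenyl]-3-{5,7-bis(benzyloxy)-2-[4-(benzyloxy)phenyl]-4-oxo-4H-chromen-3-yl}-2,3-dihydro-4H-chromen-4-one, via silyl enol ether 14 (not isolated)
Conditions: Me3SiCl (1.5 equiv) then LiN(SiMe3)2 (1.1 equiv), THF, −78 °C; evaporate, take up in CH2Cl2, filter under Ar; then 13 (1.2 equiv), [Cu(MeCN)4]OTf (10 mol%), 2,6-di-tert-butylpyridine (0.3 equiv), CH2Cl2, 0 °C to rt; silica gel chromatography
Reagents that add atoms: none
Why: Proposed new method: the closest known reaction type is the copper-catalysed α-arylation and α-alkenylation of silyl enol ethers and silyl ketene acetals with diaryl- and alkenyl(aryl)iodonium triflates, here extended to a pyranon-3-yl group, in which monovalent copper adds oxidatively to the iodonium salt to give an electrophilic flavon-3-yl trivalent copper species (the electron-poor alkenyl-type group is transferred in preference to the hindered, electron-rich trimethoxyphenyl), the enol silane attacks through C3 on the face opposite the C2 aryl group, and reductive elimination with loss of Me3SiOTf forms the C3–C3 bond as the 2,3-trans (2S,3R) isomer, which is also the thermodynamic arrangement, under base-free conditions so that no retro-oxa-Michael racemisation of C2 can occur.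

**Step 8**
Reactants: 15 (2S,3R)-5,7-bis(benzyloxy)-2-[4-(benzyloxy)phenyl]-3-{5,7-bis(benzyloxy)-2-[4-(benzyloxy)phenyl]-4-oxo-4H-chromen-3-yl}-2,3-dihydro-4H-chromen-4-one
Product: 16 (2S,3R)-5,7-dihydroxy-2-(4-hydroxyphenyl)-3-[5,7-dihydroxy-2-(4-hydroxyphenyl)-4-oxo-4H-chromen-3-yl]-2,3-dihydro-4H-chromen-4-one
Conditions: H2 (1 atm), 10% Pd/C, THF/MeOH 1:1, rt
Reagents that add atoms: none
Why: Hydrogenolysis of the six aryl benzyl ethers under neutral conditions leaves the tetrasubstituted flavone alkene, both ketones and the base-sensitive C2 and C3 stereocentres untouched.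

**Compound list**
1 | 2',4',6'-trihydroxyacetophenone (phloroacetophenone) | CC(=O)c1c(O)cc(O)cc1O | starting material
2 | 1-[2,4-bis(benzyloxy)-6-hydroxyphenyl]ethan-1-one | CC(=O)c1c(O)cc(OCc2ccccc2)cc1OCc1ccccc1 | intermediate
3 | (E)-1-[2,4-bis(benzyloxy)-6-hydroxyphenyl]-3-(dimethylamino)prop-2-en-1-one (enaminone, not isolated) | CN(C)/C=C/C(=O)c1c(O)cc(OCc2ccccc2)cc1OCc1ccccc1 | intermediate
4 | 5,7-bis(benzyloxy)-4H-chromen-4-one | O=c1ccoc2cc(OCc3ccccc3)cc(OCc3ccccc3)c12 | intermediate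
5 | [4-(benzyloxy)phenyl]boronic acid | OB(O)c1ccc(OCc2ccccc2)cc1 | starting material
6 | (2S)-5,7-bis(benzyloxy)-2-[4-(benzyloxy)phenyl]-2,3-dihydro-4H-chromen-4-one | O=C1C[C@@H](c2ccc(OCc3ccccc3)cc2)Oc2cc(OCc3ccccc3)cc(OCc3ccccc3)c12 | intermediate
7 | apigenin | O=c1cc(-c2ccc(O)cc2)oc2cc(O)cc(O)c12 | starting material
8 | 5,7-bis(benzyloxy)-2-[4-(benzyloxy)phenyl]-4H-chromen-4-one | O=c1cc(-c2ccc(OCc3ccccc3)cc2)oc2cc(OCc3ccccc3)cc(OCc3ccccc3)c12 | intermediate
9 | 3-lithio-5,7-bis(benzyloxy)-2-[4-(benzyloxy)phenyl]-4H-chromen-4-one (not isolated) | [Li]c1c(-c2ccc(OCc3ccccc3)cc2)oc2cc(OCc3ccccc3)cc(OCc3ccccc3)c2c1=O | intermediate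
10 | 5,7-bis(benzyloxy)-2-[4-(benzyloxy)phenyl]-3-iodo-4H-chromen-4-one | O=c1c(I)c(-c2ccc(OCc3ccccc3)cc2)oc2cc(OCc3ccccc3)cc(OCc3ccccc3)c12 | intermediate
11 | 3-[hydroxy(tosyloxy)iodo]-5,7-bis(benzyloxy)-2-[4-(benzyloxy)phenyl]-4H-chromen-4-one (not isolated) | Cc1ccc(S(=O)(=O)OI(O)c2c(-c3ccc(OCc4ccccc4)cc3)oc3cc(OCc4ccccc4)cc(OCc4ccccc4)c3c2=O)cc1 | intermediate
12 | [5,7-bis(benzyloxy)-2-[4-(benzyloxy)phenyl]-4-oxo-4H-chromen-3-yl](2,4,6-trimethoxyphenyl)iodonium 4-methylbenzenesulfonate (not isolated) | COc1cc(OC)c([I+]c2c(-c3ccc(OCc4ccccc4)cc3)oc3cc(OCc4ccccc4)cc(OCc4ccccc4)c3c2=O)c(OC)c1.Cc1ccc(S(=O)(=O)[O-])cc1 | intermediate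
13 | [5,7-bis(benzyloxy)-2-[4-(benzyloxy)phenyl]-4-oxo-4H-chromen-3-yl](2,4,6-trimethoxyphenyl)iodonium trifluoromethanesulfonate | COc1cc(OC)c([I+]c2c(-c3ccc(OCc4ccccc4)cc3)oc3cc(OCc4ccccc4)cc(OCc4ccccc4)c3c2=O)c(OC)c1.[O-]S(=O)(=O)C(F)(F)F | intermediate
14 | {[(2S)-5,7-bis(benzyloxy)-2-[4-(benzyloxy)phenyl]-2H-chromen-4-yl]oxy}trimethylsilane (not isolated) | C[Si](C)(C)OC1=C[C@@H](c2ccc(OCc3ccccc3)cc2)Oc2cc(OCc3ccccc3)cc(OCc3ccccc3)c12 | intermediate
15 | (2S,3R)-5,7-bis(benzyloxy)-2-[4-(benzyloxy)phenyl]-3-{5,7-bis(benzyloxy)-2-[4-(benzyloxy)phenyl]-4-oxo-4H-chromen-3-yl}-2,3-dihydro-4H-chromen-4-one (2,3-trans) | O=C1c2c(OCc3ccccc3)cc(OCc3ccccc3)cc2O[C@H](c2ccc(OCc3ccccc3)cc2)[C@H]1c1c(-c2ccc(OCc3ccccc3)cc2)oc2cc(OCc3ccccc3)cc(OCc3ccccc3)c2c1=O | intermediate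
16 | (2S,3R)-5,7-dihydroxy-2-(4-hydroxyphenyl)-3-[5,7-dihydroxy-2-(4-hydroxyphenyl)-4-oxo-4H-chromen-3-yl]-2,3-dihydro-4H-chromen-4-one (2,3-trans) | O=C1c2c(O)cc(O)cc2O[C@H](c2ccc(O)cc2)[C@H]1c1c(-c2ccc(O)cc2)oc2cc(O)cc(O)c2c1=O | target

**Totals**
Total steps: 8. Longest linear sequence: 5 (steps 1, 2, 3, 7, 8; the arm through steps 4, 5, 6, 7, 8 is equally long).

**Steps most likely to fail, with fallbacks**

Step 7. The copper-mediated transfer of the hindered flavon-3-yl group is unprecedented. The enol silane could be oxidised to the flavone, or the wrong aryl group could be transferred. The fallback performs the same polarity-reversed union on an unhindered, achiral enol silane and sets the stereocentres afterwards. It sets out from 2 and 13. Double silylation of 2 (LiN(SiMe3)2, Me3SiCl, THF, −78 °C) gives the bis(trimethylsilyl) enol ether F1. Coupling of this with 13 under [Cu(MeCN)4]OTf catalysis gives the aryl silyl ether F2, which loses its silyl group on aqueous work-up to give the 3-phenacylflavone F3. Condensation with 4-(benzyloxy)benzaldehyde (piperidinium acetate, toluene, removal of water) gives the α-(flavon-3-yl)-2'-hydroxychalcone F4. An asymmetric intramolecular oxa-Michael addition, catalysed by a cinchona-derived bifunctional thiourea (the pseudoenantiomer that gives the 2S series) at low temperature, then closes ring C with the C3 centre settling trans. The route is rejoined at 15.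

Step 6. Oxidation of the electron-poor, hindered 3-iodide may be slow, and the peracid or the hypervalent iodine intermediate may attack the benzyloxy-substituted rings. The fallback forms the carbon–iodine bond from the hypervalent iodine side by tin-to-iodine exchange, so that no oxidant meets the flavone. It sets out from 8. The 3-lithio species 9 is quenched with Bu3SnCl to give the 3-(tributylstannyl)flavone F5. This reacts with [hydroxy(tosyloxy)iodo]mesitylene in CH2Cl2 at 0 °C to give the flavon-3-yl(mesityl)iodonium tosylate F6. F6 takes the place of 13 in the coupling with 14, and the route comes back at 15.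

Step 3. The electron-rich, 5-substituted chromone may add the aryl group sluggishly, or the flavanone may ring-open under the conditions. The fallback builds the flavanone as a racemate and resolves it by a catalyst-controlled reduction. It sets out from 2. Claisen–Schmidt condensation with 4-(benzyloxy)benzaldehyde (KOH, EtOH) gives the 2'-hydroxychalcone F7. NaOAc in refluxing EtOH cyclises it to the racemic flavanone F8. Kinetic resolution by asymmetric transfer hydrogenation with RuCl[(R,R)-TsDPEN](p-cymene) and HCO2H/Et3N reduces the 2R enantiomer to the cis-(2R,4R)-flavan-4-ol F9, which is separated. The unreduced 2S ketone is 6, where the route is rejoined.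

**Further compounds**
F1 | step 7 | ({1-[2,4-bis(benzyloxy)-6-(trimethylsilyloxy)phenyl]ethenyl}oxy)trimethylsilane | C=C(O[Si](C)(C)C)c1c(O[Si](C)(C)C)cc(OCc2ccccc2)cc1OCc1ccccc1
F2 | step 7 | 1-[2,4-bis(benzyloxy)-6-(trimethylsilyloxy)phenyl]-2-{5,7-bis(benzyloxy)-2-[4-(benzyloxy)phenyl]-4-oxo-4H-chromen-3-yl}ethan-1-one | O=C(Cc1c(-c2ccc(OCc3ccccc3)cc2)oc2cc(OCc3ccccc3)cc(OCc3ccccc3)c2c1=O)c1c(O[Si](C)(C)C)cc(OCc2ccccc2)cc1OCc1ccccc1
F3 | step 7 | 1-[2,4-bis(benzyloxy)-6-hydroxyphenyl]-2-{5,7-bis(benzyloxy)-2-[4-(benzyloxy)phenyl]-4-oxo-4H-chromen-3-yl}ethan-1-one | O=C(Cc1c(-c2ccc(OCc3ccccc3)cc2)oc2cc(OCc3ccccc3)cc(OCc3ccccc3)c2c1=O)c1c(O)cc(OCc2ccccc2)cc1OCc1ccccc1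
F4 | step 7 | (E)-1-[2,4-bis(benzyloxy)-6-hydroxyphenyl]-3-[4-(benzyloxy)phenyl]-2-{5,7-bis(benzyloxy)-2-[4-(benzyloxy)phenyl]-4-oxo-4H-chromen-3-yl}prop-2-en-1-one | O=C(/C(=C/c1ccc(OCc2ccccc2)cc1)c1c(-c2ccc(OCc3ccccc3)cc2)oc2cc(OCc3ccccc3)cc(OCc3ccccc3)c2c1=O)c1c(O)cc(OCc2ccccc2)cc1OCc1ccccc1
F5 | step 6 | 5,7-bis(benzyloxy)-2-[4-(benzyloxy)phenyl]-3-(tributylstannyl)-4H-chromen-4-one | CCCC[Sn](CCCC)(CCCC)c1c(-c2ccc(OCc3ccccc3)cc2)oc2cc(OCc3ccccc3)cc(OCc3ccccc3)c2c1=O
F6 | step 6 | [5,7-bis(benzyloxy)-2-[4-(benzyloxy)phenyl]-4-oxo-4H-chromen-3-yl](2,4,6-trimethylphenyl)iodonium 4-methylbenzenesulfonate | Cc1cc(C)c([I+]c2c(-c3ccc(OCc4ccccc4)cc3)oc3cc(OCc4ccccc4)cc(OCc4ccccc4)c3c2=O)c(C)c1.Cc1ccc(S(=O)(=O)[O-])cc1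
F7 | step 3 | (E)-1-[2,4-bis(benzyloxy)-6-hydroxyphenyl]-3-[4-(benzyloxy)phenyl]prop-2-en-1-one | O=C(/C=C/c1ccc(OCc2ccccc2)cc1)c1c(O)cc(OCc2ccccc2)cc1OCc1ccccc1
F8 | step 3 | racemic 5,7-bis(benzyloxy)-2-[4-(benzyloxy)phenyl]-2,3-dihydro-4H-chromen-4-one | O=C1CC(c2ccc(OCc3ccccc3)cc2)Oc2cc(OCc3ccccc3)cc(OCc3ccccc3)c12
F9 | step 3 | (2R,4R)-5,7-bis(benzyloxy)-2-[4-(benzyloxy)phenyl]-3,4-dihydro-2H-chromen-4-ol (2,4-cis) | O[C@@H]1C[C@H](c2ccc(OCc3ccccc3)cc2)Oc2cc(OCc3ccccc3)cc(OCc3ccccc3)c12
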